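## Structural features

The target 18 is a flavanone. A benzene ring A is fused to a dihydropyran-4-one ring C (O1, C2, C3, C4, C4a, C8a), and a 4-methoxyphenyl ring B sits on C2. Ring A carries hydroxyl groups at C5 and C7 and a 3-methylbut-2-enyl (prenyl) chain at C6 between them; the C5 hydroxyl is hydrogen-bonded to the C4 carbonyl. C2 is the only stereocentre and is S, so no stereocentres stand next to each other and only absolute control is needed. The C2–O1 bond is fragile: it is benzylic, activated by the para-methoxy group and β to the ketone, so base opens ring C to the chalcone and strong acid ionises it, and either path racemises C2. The prenyl alkene is also fragile: acid closes it onto a neighbouring phenol, electrophilic oxidants attack it and it would not survive hydrogenolysis. The real difficulties are to set C2 as one enantiomer and to place the prenyl group at C6 and not at C8. C2 carries O1, ring B and the two-carbon arm C3–C4. Once O1–C2 and C4–C4a are cut, the ring A phenol has the prenyl group para to O1 and two identical protected oxygens, so a mirror plane through O1 and C6 makes the two carbons ortho to O1 identical. The descriptor S of the open-chain ether and of the flavanone denotes the same spatial arrangement (O1 > ring B > vinyl or C3 > H), so the structures of the coupling partners and of the coupled ether are consistent and are used unchanged.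

## Logic of the disconnections

18 to 17: the two phenolic O–H groups are traced back to two O–CH2OCH3 acetals. The cut is made there because ring A must stay masked through base, borane, oxidant and acylation, and because the same acetals earlier serve as directing groups. The gain is a ring A without acidic protons. The demand is an acetal cleavage that spares the prenyl alkene and the C2–O1 bond.

17 to 15: the C4–C4a bond is cut, which opens ring C and returns C4 to a carboxylic acid on the ether chain. The ring A fragment is symmetric, so acylation at either ortho carbon gives the same 6-prenyl product and no regiochemical control is needed. The demand is a ring closure mild enough not to ionise the C2–O1 bond or strip the acetals.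

15 to 13 to 11: no skeletal bond is cut. The C4 acid is traced back through the primary alcohol to a terminal vinyl group, so C3 and C4 come from the alkene left by an allylic substitution. The demand is a hydroboration that takes the monosubstituted alkene and leaves the trisubstituted prenyl alkene, followed by an oxidation that touches neither the electron-rich ring nor the alkene.

11 to 7 and 9: the O1–C2 bond is cut, which divides the molecule into two achiral fragments of similar size and removes the only stereocentre. The forward step must join a phenoxide oxygen to the aryl-bearing terminus of an allyl unit with control of the face, with branched selectivity and with O-alkylation in preference to C-alkylation.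

7 to 6 to 3 and 4: the aryl–CH2 bond C6–C1'' is cut, then the O–Si bond. The carbon between the two acetal oxygens is the most readily metalated position once the third oxygen carries a bulky silyl group, so the prenyl group enters at one defined position and the ring stays symmetric. The demand is lithiation at that carbon only, and coupling at the primary carbon of 4 without allylic transposition.

3 to 2 to 1: the O–Si bond and two O–CH2 bonds are cut, which leads to the symmetric triol. The demand is a twofold protection of three equivalent hydroxyls, which is statistical and is accepted because it is the first step on a cheap material.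

9 to 8: the O–C(=O) bond of the carbonate is cut. The demand is only the acylation of a primary allylic alcohol.

## Other disconnections considered

Alternative 1: Ring A is dismantled into a four-carbon unit (C5, C8, C8a, C4a) and a two-carbon alkyne (C6, C7).
- Forward step: irradiation of the diazoketone (2S)-6-(2-diazoacetyl)-2-(4-methoxyphenyl)-2,3-dihydro-4H-pyran-4-one A2 would trigger a Wolff rearrangement that joins C8 to C8a and gives the vinylketene A4. This would add across the siloxyalkyne triisopropyl[(5-methylhex-4-en-1-yn-1-yl)oxy]silane A3; four-electron ring opening and six-electron ring closure of the adduct would then give (S)-5-hydroxy-4'-methoxy-6-prenyl-7-(triisopropylsilyloxy)flavanone A1. The bonds C5–C6, C7–C8 and C4a–C5 form.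
- In its favour: the polarisation of A3 fixes the prenyl group at C6 by construction, so no symmetry argument and no directed lithiation are needed. The 5-hydroxyl appears free, and only one silyl ether remains, removable with buffered fluoride. On the end game this is better than the chosen plan, which ends with acid next to a prenyl group. C2 is a spectator in a neutral pericyclic cascade, which is equal or better for its integrity than an acylation.
- Against it: A2 needs C2 set beforehand in a base-sensitive dihydropyranone, followed by a diazo transfer in the presence of two enolisable positions. A3 needs ynolate chemistry. The ketene A4 carries an alkoxy and an acyl substituent, a pattern for which the cascade is less well charted.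
- Comparison: on structure the chosen plan is simpler, with two achiral fragments. On mechanism Alternative 1 is more elegant but less predictable. On step economy it is expected to be longer.

Alternative 2: The C6–C1'' bond is cut on the intact flavanone.
- Forward step: the 5-O-(1,1-dimethylallyl) ether A6, (S)-7-O-tert-butyldimethylsilyl-5-O-(2-methylbut-3-en-2-yl)-4'-methoxyflavanone, would undergo an aromatic Claisen rearrangement. The temporary O5–C bond breaks, C6–C1'' forms with allyl inversion, and re-aromatisation gives (S)-7-O-tert-butyldimethylsilyl-5-hydroxy-4'-methoxy-6-prenylflavanone A5.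
- In its favour: starting from the parent flavanone (S)-5,7-dihydroxy-4'-methoxyflavanone A7 it would be the shortest route, so it is better on step economy. From O5 the only free ortho carbon is C6, so regiocontrol equals that of the chosen plan. The key step is concerted and needs neither acid nor base.
- Against it: the tertiary allyl group must be put on the chelated, hindered 5-hydroxyl, in practice by a tertiary propargylic electrophile with base and then partial hydrogenation. Base threatens ring C and C2. Heating A6 invites a further shift to C8, loss of the tertiary group by elimination, and thermal racemisation. The enantiopurity of A7 from natural sources is not assured.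
- Comparison: the chosen plan is longer but sets C2 by a catalyst and never exposes the finished flavanone to base or strong heat. On absolute stereocontrol the chosen plan is the better; on step count Alternative 2 is.

Alternative 3: The C2–C1' bond is cut.
- Forward step: 4-methoxyphenylboronic acid A10 would add to C2 of 5,7-bis(methoxymethoxy)-6-prenylchromone A9 under a chiral divalent palladium catalyst, Pd(OCOCF3)2 with a pyridine–oxazoline ligand. Transmetalation, insertion of the enone and protonolysis would give (S)-5,7-bis(methoxymethoxy)-4'-methoxy-6-prenylflavanone A8, which is identical with 17.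
- In its favour: the C–C bond and the stereocentre are made in one catalytic step on the assembled bicycle, without redox work on a side chain. After the key step only one step remains, which is better than the four of the chosen plan. The last step is the same in both plans, so they are equal there.
- Against it: A9 must be made as the pure 6-prenyl isomer, so the 6-versus-8 problem that the chosen plan removes by symmetry returns when the chromone ring is built. A9 is a doubly donor-substituted, peri-substituted enone and so a weak acceptor. The aqueous acidic medium at elevated temperature endangers the acetals. An aryl–palladium species may also insert the prenyl alkene.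
- Comparison: Alternative 3 is more convergent. The chosen plan is more secure in regiochemistry and in chemoselectivity towards the prenyl group. Overall step counts are expected to be similar.

Key step: step 6

Remark: the (Sa,Sc,Sc) enantiomer of the ligand is assumed, on the accepted facial model of this catalyst family for aryl-substituted allyl carbonates and heteroatom nucleophiles, to give the (S)-ether; the antipode is equally available if correlation of 11 shows the opposite sense.

Step 1
Reactants: 1 phloroglucinol (benzene-1,3,5-triol)
Product: 2 3,5-bis(methoxymethoxy)phenol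
Conditions: MOMCl (2.0 equiv), i-Pr2NEt (2.2 equiv), THF, 0 °C to rt; chromatography
Reagents that add atoms: chloromethyl methyl ether, COCCl
Why: O-alkylation of phenoxide by an α-chloro ether (Williamson type); the three hydroxyls are equivalent, so the twofold protection is statistical and 2 is separated from mono- and tris-ether, the mono-ether being recycled.

Step 2
Reactants: 2 3,5-bis(methoxymethoxy)phenol
Product: 3 [3,5-bis(methoxymethoxy)phenoxy]tri(propan-2-yl)silane
Conditions: TIPSCl, imidazole, DMF, rt
Reagents that add atoms: chlorotri(propan-2-yl)silane, CC(C)[Si](Cl)(C(C)C)C(C)C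
Why: Silylation of a phenol; the bulky triisopropylsilyl group resists n-BuLi, shields the two flanking ring carbons and is slow to migrate from O to C.

Step 3
Reactants: 3 [3,5-bis(methoxymethoxy)phenoxy]tri(propan-2-yl)silane; 4 prenyl bromide (1-bromo-3-methylbut-2-ene)
Product: 6 [3,5-bis(methoxymethoxy)-4-(3-methylbut-2-en-1-yl)phenoxy]tri(propan-2-yl)silane, via aryllithium 5 (not isolated)
Conditions: n-BuLi (1.1 equiv), THF, 0 °C, 1 h; then CuBr·SMe2 (10 mol %), 4 (1.3 equiv), −78 °C to rt
Reagents that add atoms: none
Why: Directed ortho-metalation: the ring carbon flanked by two chelating acetal oxygens is the kinetically most acidic, while the positions next to the silyloxy group are shielded; the aryllithium then couples with the primary allylic bromide, catalytic copper favouring direct substitution over allylic transposition.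

Step 4
Reactants: 6 [3,5-bis(methoxymethoxy)-4-(3-methylbut-2-en-1-yl)phenoxy]tri(propan-2-yl)silane
Product: 7 3,5-bis(methoxymethoxy)-4-(3-methylbut-2-en-1-yl)phenol
Conditions: TBAF (1.1 equiv), THF, 0 °C
Reagents that add atoms: none
Why: Fluoride-induced cleavage of the aryl silyl ether; acetals and alkene are inert to fluoride.

Step 5
Reactants: 8 (E)-4-methoxycinnamyl alcohol ((2E)-3-(4-methoxyphenyl)prop-2-en-1-ol)
Product: 9 (E)-3-(4-methoxyphenyl)allyl methyl carbonate
Conditions: ClCO2Me, pyridine, CH2Cl2, 0 °C
Reagents that add atoms: methyl chloroformate, COC(=O)Cl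
Why: Acylation of a primary allylic alcohol by a chloroformate with pyridine as base; the E alkene is untouched.

Step 6
Reactants: 7 3,5-bis(methoxymethoxy)-4-(3-methylbut-2-en-1-yl)phenol; 9 (E)-3-(4-methoxyphenyl)allyl methyl carbonate
Product: 11 1-{[(1S)-1-(4-methoxyphenyl)prop-2-en-1-yl]oxy}-3,5-bis(methoxymethoxy)-4-(3-methylbut-2-en-1-yl)benzene, via lithium phenoxide 10 (not isolated)
Conditions: n-BuLi (1.0 equiv), THF, 0 °C; then 9 (1.2 equiv), [Ir(cod)Cl]2 (2 mol %), (Sa,Sc,Sc)-O,O'-(1,1'-binaphthalene-2,2'-diyl) N,N-bis(1-phenylethyl)phosphoramidite (4 mol %, pre-activated with n-PrNH2), THF, rt; chromatography on Et3N-deactivated silica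
Reagents that add atoms: none
Why: [Ir(cod)Cl]2 and the phosphoramidite, once cyclometalated by base, give a univalent iridium complex that ionises 9, with loss of CO2 and methoxide, to an allyl complex of trivalent iridium. Lithium phenoxide 10 attacks this complex outer-sphere, anti to the metal, at the aryl-bearing terminus, forming the O1–C2 bond; no ring closes. The closest known reaction type is the iridium–phosphoramidite, branched-selective asymmetric allylic etherification of cinnamyl carbonates with alkali aryloxides. C2 is controlled by the catalyst alone: the metallacycle fixes the orientation of the allyl ligand and leaves one face of the benzylic terminus open, and both substrates are achiral. The step needs branched over linear substitution, which the catalyst imposes and the cation-stabilising 4-methoxyphenyl group at the attacked terminus reinforces. It needs O- over C-allylation of a very electron-rich phenoxide, secured by the lithium counter-ion in THF at room temperature, and the mirror symmetry of 10 leaves no regiochemical question on the nucleophile. It also needs the product to resist re-ionisation and [3,3] shift, which is helped by the poor leaving-group ability of the electron-rich aryloxide, by stopping at full conversion and by never heating 11.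

Step 7
Reactants: 11 1-{[(1S)-1-(4-methoxyphenyl)prop-2-en-1-yl]oxy}-3,5-bis(methoxymethoxy)-4-(3-methylbut-2-en-1-yl)benzene
Product: 13 (3S)-3-[3,5-bis(methoxymethoxy)-4-(3-methylbut-2-en-1-yl)phenoxy]-3-(4-methoxyphenyl)propan-1-ol, via B-alkyl-9-BBN adduct 12 (not isolated)
Conditions: 9-BBN (1.3 equiv), THF, 0 °C to rt; then 3 M aq NaOH, 30% H2O2, 0 °C
Reagents that add atoms: hydrogen peroxide, OO
Why: Anti-Markovnikov hydroboration–oxidation; the bulky 9-BBN places boron on the terminal carbon and reacts with the monosubstituted vinyl group far faster than with the trisubstituted prenyl alkene, and C2 is not involved.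

Step 8
Reactants: 13 (3S)-3-[3,5-bis(methoxymethoxy)-4-(3-methylbut-2-en-1-yl)phenoxy]-3-(4-methoxyphenyl)propan-1-ol
Product: 15 (3S)-3-[3,5-bis(methoxymethoxy)-4-(3-methylbut-2-en-1-yl)phenoxy]-3-(4-methoxyphenyl)propanoic acid, via aldehyde 14 (not isolated)
Conditions: TEMPO (20 mol %), PhI(OAc)2 (2.2 equiv), MeCN/H2O (1:1), rt
Reagents that add atoms: water, O
Why: Nitroxyl-catalysed oxidation of the primary alcohol to the aldehyde, whose hydrate is oxidised on to the acid in the aqueous medium; the weakly acidic conditions spare the alkene, the electron-rich ring and the acetals and do not promote β-elimination of the aryloxide.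

Step 9
Reactants: 15 (3S)-3-[3,5-bis(methoxymethoxy)-4-(3-methylbut-2-en-1-yl)phenoxy]-3-(4-methoxyphenyl)propanoic acid
Product: 17 (2S)-5,7-bis(methoxymethoxy)-2-(4-methoxyphenyl)-6-(3-methylbut-2-en-1-yl)chroman-4-one, via mixed anhydride 16 (not isolated)
Conditions: (CF3CO)2O (1.2 equiv), 2,6-di-tert-butyl-4-methylpyridine (2.5 equiv), CH2Cl2, −20 to 0 °C; aq NaHCO3
Reagents that add atoms: none
Why: Intramolecular Friedel–Crafts acylation through the acyl trifluoroacetate, closing the six-membered ring C at a ring carbon activated by three oxygen substituents; the two ortho carbons are equivalent, so only the 6-prenyl isomer can form. The hindered pyridine takes up the acid so that the C2–O1 bond and the acetals are not ionised, and no bond to C2 is broken.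

Step 10
Reactants: 17 (2S)-5,7-bis(methoxymethoxy)-2-(4-methoxyphenyl)-6-(3-methylbut-2-en-1-yl)chroman-4-one
Product: 18 (2S)-5,7-dihydroxy-2-(4-methoxyphenyl)-6-(3-methylbut-2-en-1-yl)chroman-4-one
Conditions: 3 M aq HCl, MeOH, 45 °C, stopped at full conversion
Reagents that add atoms: none
Why: Acid-catalysed solvolysis of the two aryl methoxymethyl acetals (transacetalisation to dimethoxymethane), the customary unmasking for prenylated flavanones; moderate temperature and short exposure limit closure of the prenyl group onto a phenol and ionisation at C2.

Compound list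

1 | phloroglucinol (benzene-1,3,5-triol) | Oc1cc(O)cc(O)c1 | starting material
2 | 3,5-bis(methoxymethoxy)phenol | COCOc1cc(O)cc(OCOC)c1 | intermediate
3 | [3,5-bis(methoxymethoxy)phenoxy]tri(propan-2-yl)silane | COCOc1cc(OCOC)cc(O[Si](C(C)C)(C(C)C)C(C)C)c1 | intermediate
4 | prenyl bromide (1-bromo-3-methylbut-2-ene) | CC(C)=CCBr | starting material
5 | [2,6-bis(methoxymethoxy)-4-(triisopropylsilyloxy)phenyl]lithium | [Li]c1c(OCOC)cc(O[Si](C(C)C)(C(C)C)C(C)C)cc1OCOC | intermediate (not isolated)
6 | [3,5-bis(methoxymethoxy)-4-(3-methylbut-2-en-1-yl)phenoxy]tri(propan-2-yl)silane | COCOc1cc(O[Si](C(C)C)(C(C)C)C(C)C)cc(OCOC)c1CC=C(C)C | intermediate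
7 | 3,5-bis(methoxymethoxy)-4-(3-methylbut-2-en-1-yl)phenol | Oc1cc(OCOC)c(CC=C(C)C)c(OCOC)c1 | intermediate
8 | (E)-4-methoxycinnamyl alcohol | COc1ccc(/C=C/CO)cc1 | starting material
9 | (E)-3-(4-methoxyphenyl)allyl methyl carbonate | COC(=O)OC/C=C/c1ccc(OC)cc1 | intermediate
10 | lithium 3,5-bis(methoxymethoxy)-4-(3-methylbut-2-en-1-yl)phenoxide | [Li]Oc1cc(OCOC)c(CC=C(C)C)c(OCOC)c1 | intermediate (not isolated)
11 | 1-{[(1S)-1-(4-methoxyphenyl)prop-2-en-1-yl]oxy}-3,5-bis(methoxymethoxy)-4-(3-methylbut-2-en-1-yl)benzene | COc1ccc([C@@H](Oc2cc(OCOC)c(CC=C(C)C)c(OCOC)c2)C=C)cc1 | intermediate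
12 | 9-{(3S)-3-[3,5-bis(methoxymethoxy)-4-(3-methylbut-2-en-1-yl)phenoxy]-3-(4-methoxyphenyl)propyl}-9-borabicyclo[3.3.1]nonane | COc1ccc([C@@H](Oc2cc(OCOC)c(CC=C(C)C)c(OCOC)c2)CCB3C4CCCC3CCC4)cc1 | intermediate (not isolated)
13 | (3S)-3-[3,5-bis(methoxymethoxy)-4-(3-methylbut-2-en-1-yl)phenoxy]-3-(4-methoxyphenyl)propan-1-ol | COc1ccc([C@@H](Oc2cc(OCOC)c(CC=C(C)C)c(OCOC)c2)CCO)cc1 | intermediate
14 | (3S)-3-[3,5-bis(methoxymethoxy)-4-(3-methylbut-2-en-1-yl)phenoxy]-3-(4-methoxyphenyl)propanal | COc1ccc([C@@H](Oc2cc(OCOC)c(CC=C(C)C)c(OCOC)c2)CC=O)cc1 | intermediate (not isolated)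
15 | (3S)-3-[3,5-bis(methoxymethoxy)-4-(3-methylbut-2-en-1-yl)phenoxy]-3-(4-methoxyphenyl)propanoic acid | COc1ccc([C@@H](Oc2cc(OCOC)c(CC=C(C)C)c(OCOC)c2)CC(=O)O)cc1 | intermediate
16 | (3S)-3-[3,5-bis(methoxymethoxy)-4-(3-methylbut-2-en-1-yl)phenoxy]-3-(4-methoxyphenyl)propanoic trifluoroacetic anhydride | COc1ccc([C@@H](Oc2cc(OCOC)c(CC=C(C)C)c(OCOC)c2)CC(=O)OC(=O)C(F)(F)F)cc1 | intermediate (not isolated)
17 | (2S)-5,7-bis(methoxymethoxy)-2-(4-methoxyphenyl)-6-(3-methylbut-2-en-1-yl)chroman-4-one | COc1ccc([C@@H]2CC(=O)c3c(cc(OCOC)c(CC=C(C)C)c3OCOC)O2)cc1 | intermediate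
18 | (2S)-5,7-dihydroxy-2-(4-methoxyphenyl)-6-(3-methylbut-2-en-1-yl)chroman-4-one | COc1ccc([C@@H]2CC(=O)c3c(cc(O)c(CC=C(C)C)c3O)O2)cc1 | target

Total step count: 10. Longest linear sequence: 9 (steps 1 to 4 and 6 to 10); step 5 is the one-step side branch.

Least certain steps

Step 6 (key step).
- What may go wrong: allylation at a ring carbon of the very electron-rich phenoxide instead of at oxygen; partial formation of the linear ether; loss of enantiopurity through re-ionisation of the branched ether, which the 4-methoxyphenyl group makes easier; transfer of the methoxycarbonyl group from 9 to the phenoxide; and [3,3] shift of the product if it is warmed.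
- Fallback, from 7 back to the route at 13: commercial 3-chloro-1-(4-methoxyphenyl)propan-1-one F1 would be reduced with BH3·SMe2 and catalytic (S)-2-methyl-CBS-oxazaborolidine (CBS reduction) to (1R)-3-chloro-1-(4-methoxyphenyl)propan-1-ol F2. Mitsunobu coupling of F2 with 7 (PPh3, DIAD, toluene, 0 °C) should give, with inversion, 1-{[(1S)-3-chloro-1-(4-methoxyphenyl)propyl]oxy}-3,5-bis(methoxymethoxy)-4-(3-methylbut-2-en-1-yl)benzene F3. Displacement of chloride with KOAc and catalytic NaI in DMF at 60 °C would give (3S)-3-[3,5-bis(methoxymethoxy)-4-(3-methylbut-2-en-1-yl)phenoxy]-3-(4-methoxyphenyl)propyl acetate F4, and K2CO3 in MeOH would release 13. This replaces steps 5 to 7 by four operations and sets C2 by reduction and inversion instead of by allylic substitution.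

Step 9.
- What may go wrong: sluggish ring closure under buffered conditions; or, with too little buffer, ionisation of the C2–O1 bond, loss of an acetal, or trifluoroacetylation of ring A.
- Fallback, from 15 back to the route at 17: amide coupling with Me2NH·HCl (EDC·HCl, HOBt, i-Pr2NEt) would give (3S)-3-[3,5-bis(methoxymethoxy)-4-(3-methylbut-2-en-1-yl)phenoxy]-3-(4-methoxyphenyl)-N,N-dimethylpropanamide F5. Activation with Tf2O and 2-fluoropyridine in CH2Cl2 at −78 to 0 °C (intramolecular Vilsmeier–Haack-type arylation of an activated amide) should close ring C to the cyclic iminium salt (2S)-N-[5,7-bis(methoxymethoxy)-2-(4-methoxyphenyl)-6-(3-methylbut-2-en-1-yl)chroman-4-ylidene]-N-methylmethanaminium trifluoromethanesulfonate F6. Hydrolysis with aqueous NaHCO3 would give 17. The medium stays buffered by a pyridine throughout.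

Step 10.
- What may go wrong: acid-induced closure of the prenyl alkene onto the C5 or C7 hydroxyl, and partial racemisation by ionisation at C2 during prolonged heating.
- Fallback, from 17 back to the route at 18: TMSOTf and 2,2'-bipyridyl in MeCN at 0 °C would exchange both aryl acetals for silyl ethers under non-protic conditions, giving (2S)-2-(4-methoxyphenyl)-6-(3-methylbut-2-en-1-yl)-5,7-bis(trimethylsilyloxy)chroman-4-one F7. Neutral aqueous work-up would hydrolyse F7 to 18.

Step 3.
- What may go wrong: metalation next to the silyloxy group followed by silyl migration to carbon, or coupling with allylic transposition to the 1,1-dimethylallyl isomer.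
- Fallback, from 1 and 4 back to the route at 6: direct C-alkylation of 1 with 4 in aqueous KOH at 0 °C would give 2-(3-methylbut-2-en-1-yl)benzene-1,3,5-triol F8. Silylation of its unhindered hydroxyl para to the prenyl group (TIPSCl, imidazole, DMF, 0 °C) would give 2-(3-methylbut-2-en-1-yl)-5-[tri(propan-2-yl)silyloxy]benzene-1,3-diol F9. MOMCl and i-Pr2NEt would protect the two remaining hydroxyls to give 6. The regiochemistry is then set by the symmetry of 1 and not by lithiation.

Further compounds

F1 | step 6 | 3-chloro-1-(4-methoxyphenyl)propan-1-one | COc1ccc(C(=O)CCCl)cc1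
F2 | step 6 | (1R)-3-chloro-1-(4-methoxyphenyl)propan-1-ol | COc1ccc([C@H](O)CCCl)cc1
F3 | step 6 | 1-{[(1S)-3-chloro-1-(4-methoxyphenyl)propyl]oxy}-3,5-bis(methoxymethoxy)-4-(3-methylbut-2-en-1-yl)benzene | COc1ccc([C@@H](Oc2cc(OCOC)c(CC=C(C)C)c(OCOC)c2)CCCl)cc1
F4 | step 6 | (3S)-3-[3,5-bis(methoxymethoxy)-4-(3-methylbut-2-en-1-yl)phenoxy]-3-(4-methoxyphenyl)propyl acetate | COc1ccc([C@@H](Oc2cc(OCOC)c(CC=C(C)C)c(OCOC)c2)CCOC(C)=O)cc1
F5 | step 9 | (3S)-3-[3,5-bis(methoxymethoxy)-4-(3-methylbut-2-en-1-yl)phenoxy]-3-(4-methoxyphenyl)-N,N-dimethylpropanamide | COc1ccc([C@@H](Oc2cc(OCOC)c(CC=C(C)C)c(OCOC)c2)CC(=O)N(C)C)cc1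
F6 | step 9 | (2S)-N-[5,7-bis(methoxymethoxy)-2-(4-methoxyphenyl)-6-(3-methylbut-2-en-1-yl)chroman-4-ylidene]-N-methylmethanaminium trifluoromethanesulfonate | COc1ccc([C@@H]2CC(=[N+](C)C)c3c(cc(OCOC)c(CC=C(C)C)c3OCOC)O2)cc1.[O-]S(=O)(=O)C(F)(F)F
F7 | step 10 | (2S)-2-(4-methoxyphenyl)-6-(3-methylbut-2-en-1-yl)-5,7-bis(trimethylsilyloxy)chroman-4-one | COc1ccc([C@@H]2CC(=O)c3c(cc(O[Si](C)(C)C)c(CC=C(C)C)c3O[Si](C)(C)C)O2)cc1
F8 | step 3 | 2-(3-methylbut-2-en-1-yl)benzene-1,3,5-triol | CC(C)=CCc1c(O)cc(O)cc1O
F9 | step 3 | 2-(3-methylbut-2-en-1-yl)-5-[tri(propan-2-yl)silyloxy]benzene-1,3-diol | CC(C)=CCc1c(O)cc(O[Si](C(C)C)(C(C)C)C(C)C)cc1O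
A1 | alternative 1 | (S)-5-hydroxy-4'-methoxy-6-prenyl-7-(triisopropylsilyloxy)flavanone | COc1ccc([C@@H]2CC(=O)c3c(cc(O[Si](C(C)C)(C(C)C)C(C)C)c(CC=C(C)C)c3O)O2)cc1
A2 | alternative 1 | (2S)-6-(2-diazoacetyl)-2-(4-methoxyphenyl)-2,3-dihydro-4H-pyran-4-one | COc1ccc([C@@H]2CC(=O)C=C(C(=O)C=[N+]=[N-])O2)cc1
A3 | alternative 1 | triisopropyl[(5-methylhex-4-en-1-yn-1-yl)oxy]silane | CC(C)=CCC#CO[Si](C(C)C)(C(C)C)C(C)C
A4 | alternative 1 | 2-[(2S)-2-(4-methoxyphenyl)-4-oxo-3,4-dihydro-2H-pyran-6-yl]ethen-1-one (vinylketene) | COc1ccc([C@@H]2CC(=O)C=C(C=C=O)O2)cc1
A5 | alternative 2 | (S)-7-O-tert-butyldimethylsilyl-5-hydroxy-4'-methoxy-6-prenylflavanone | COc1ccc([C@@H]2CC(=O)c3c(cc(O[Si](C)(C)C(C)(C)C)c(CC=C(C)C)c3O)O2)cc1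
A6 | alternative 2 | (S)-7-O-tert-butyldimethylsilyl-5-O-(2-methylbut-3-en-2-yl)-4'-methoxyflavanone | COc1ccc([C@@H]2CC(=O)c3c(cc(O[Si](C)(C)C(C)(C)C)cc3OC(C)(C)C=C)O2)cc1
A7 | alternative 2 | (S)-5,7-dihydroxy-4'-methoxyflavanone | COc1ccc([C@@H]2CC(=O)c3c(cc(O)cc3O)O2)cc1
A8 | alternative 3 | (S)-5,7-bis(methoxymethoxy)-4'-methoxy-6-prenylflavanone | COc1ccc([C@@H]2CC(=O)c3c(cc(OCOC)c(CC=C(C)C)c3OCOC)O2)cc1
A9 | alternative 3 | 5,7-bis(methoxymethoxy)-6-(3-methylbut-2-en-1-yl)-4H-chromen-4-one | COCOc1cc2occc(=O)c2c(OCOC)c1CC=C(C)C
A10 | alternative 3 | 4-methoxyphenylboronic acid | COc1ccc(B(O)O)cc1
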